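**Plan**

Numbering used: lactone O1, C2(=O), C3, C4(OH), C5(CH3); side chain C6H2, C7(CH3)(OH), C8–C16, then the arene.
Retrosynthetic cuts, in order: aryl O–benzyl; C6–I (helper); C5–O1 (ring closure); C3–C4 (acetate aldol); C5=C6 (Wittig); C8–C9 (epoxide opening); C16–aryl.
Forward: the chain is built linearly (aryl–alkyl coupling, epoxide opening, oxidation, olefination, aldol). The oxolanone, the only ring made, is closed last by iodolactonization of the open-chain acid; iodine and benzyl are then removed.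
Stereochemistry: C7 is bought with (S)-2-methylglycidol and never touched; C4 comes from the (S)-HYTRA acetate aldol; C5 is set in the ring closure by the C4 carbinol (1,2-induction).
Enabling feature: C4 is an allylic carbinol next to the trisubstituted C5=C6 alkene, and the carboxyl carbon C2 stands 1,4 to C5. One 5-exo attack of the carboxylate on the iodonium ion at the tertiary carbon C5 therefore makes the C5–O1 bond, the ring and the quaternary stereocentre at once; iodine at C6 is a temporary activating group.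

Key step: step 7

Remark: 4-(benzyloxy)phenylmagnesium bromide (THF solution), (S)-2-methylglycidol and (S)-HYTRA are taken as purchased; the target is read as (4S,5S) in the ring and (R) at the side-chain carbinol.

Step 1
Reactants: 1 4-(benzyloxy)phenylmagnesium bromide; 2 1,8-dibromooctane
Product: 3 1-(benzyloxy)-4-(8-bromooctyl)benzene
Conditions: 2 (3 equiv), Li2CuCl4 (3 mol %), THF, −10 °C to rt, slow addition of 1
Reagents that add atoms: none
Why: Copper-catalysed Kumada-type sp2–sp3 cross-coupling of an aryl Grignard reagent with a primary alkyl bromide, in which the excess of dibromide should hold back double arylation; no stereocentre is involved.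

Step 2
Reactants: 3 1-(benzyloxy)-4-(8-bromooctyl)benzene; 4 (S)-2-methylglycidol [(2S)-(2-methyloxiran-2-yl)methanol]
Product: 6 (2R)-11-[4-(benzyloxy)phenyl]-2-methylundecane-1,2-diol, via Grignard reagent 5 (not isolated)
Conditions: 3 (2.2 equiv), Mg, THF, 40 °C; then CuI (10 mol %), 4 (1 equiv), THF, −30 to 0 °C; aq. NH4Cl
Reagents that add atoms: none
Why: Copper-catalysed SN2 opening of the 2,2-disubstituted epoxide at its CH2 carbon by the alkyl Grignard reagent (the first equivalent is consumed by the hydroxyl group); no bond to the quaternary carbon is broken, so C7 keeps the configuration of 4 and only its CIP descriptor changes from S to R.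

Step 3
Reactants: 6 (2R)-11-[4-(benzyloxy)phenyl]-2-methylundecane-1,2-diol
Product: 7 (2R)-11-[4-(benzyloxy)phenyl]-2-hydroxy-2-methylundecanal
Conditions: IBX (1.3 equiv), DMSO, rt
Reagents that add atoms: none
Why: IBX oxidation of the primary carbinol of a 1,2-diol to the α-hydroxy aldehyde without glycol cleavage; the tertiary carbinol cannot be oxidised and C7 bears no hydrogen, so it cannot epimerise.

Step 4
Reactants: 7 (2R)-11-[4-(benzyloxy)phenyl]-2-hydroxy-2-methylundecanal; 8 2-(triphenylphosphoranylidene)propanal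
Product: 9 (2E,4R)-13-[4-(benzyloxy)phenyl]-4-hydroxy-2,4-dimethyltridec-2-enal
Conditions: 8 (1.5 equiv), toluene, 70 °C
Reagents that add atoms: none
Why: Wittig olefination with a stabilised ylide, which should give the E-enal (C4 and C7 trans) under thermodynamic control of the oxaphosphetane; the γ-hydroxy E-enal cannot close to a lactol and no stereocentre is touched.

Step 5
Reactants: 9 (2E,4R)-13-[4-(benzyloxy)phenyl]-4-hydroxy-2,4-dimethyltridec-2-enal; 10 (S)-HYTRA [(1S)-2-hydroxy-1,2,2-triphenylethyl acetate]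
Product: 12 (1S)-2-hydroxy-1,2,2-triphenylethyl (3S,4E,6R)-15-[4-(benzyloxy)phenyl]-3,6-dihydroxy-4,6-dimethylpentadec-4-enoate, via dilithiated HYTRA 11 (not isolated)
Conditions: 10 (2.5 equiv), LiN(i-Pr)2 (5.2 equiv), THF, −78 to 0 °C; then 9, THF/2-methylbutane, −115 °C; aq. NH4Cl
Reagents that add atoms: none
Why: Auxiliary-controlled acetate aldol addition (1,2-addition) of doubly deprotonated HYTRA to the enal, which should set C4 as S because the (R)-reagent gives (R)-3-hydroxy-4-methylpentanoic acid from 2-methylpropanal and the alkenyl group has the same CIP rank over CH2CO as isopropyl; one equivalent of the dianion only deprotonates the C7 hydroxyl.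

Step 6
Reactants: 12 (1S)-2-hydroxy-1,2,2-triphenylethyl (3S,4E,6R)-15-[4-(benzyloxy)phenyl]-3,6-dihydroxy-4,6-dimethylpentadec-4-enoate
Product: 13 (3S,4E,6R)-15-[4-(benzyloxy)phenyl]-3,6-dihydroxy-4,6-dimethylpentadec-4-enoic acid
Conditions: KOH, MeOH/H2O, 50 °C; then 1 M HCl to pH 3, 0 °C
Reagents that add atoms: potassium hydroxide, [K+].[OH-]
Why: Saponification of the auxiliary ester, in which the β-hydroxy carboxylate should neither eliminate nor epimerise, and brief cold acidification should spare the two allylic carbinols.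

Step 7
Reactants: 13 (3S,4E,6R)-15-[4-(benzyloxy)phenyl]-3,6-dihydroxy-4,6-dimethylpentadec-4-enoic acid
Product: 14 (4S,5R)-5-{(1S,2R)-11-[4-(benzyloxy)phenyl]-2-hydroxy-1-iodo-2-methylundecyl}-4-hydroxy-5-methyloxolan-2-one
Conditions: I2 (3 equiv), NaHCO3 (3 equiv), MeCN, 0 °C, dark, short reaction time; aq. Na2S2O3
Reagents that add atoms: iodine, [I][I]
Why: Reversible transfer of iodonium to the C5=C6 alkene of the carboxylate is followed by anti opening of the iodonium ion at the more substituted carbon C5 by the carboxylate oxygen, which forms the C5–O1 bond and the oxolanone ring in a 5-exo closure (the 6-endo alternative would need attack at the neopentyl carbon C6). The closest known reaction type is the kinetic iodolactonization of 3-hydroxy-4-alkenoic acids, which gives cis-4-hydroxy-5-(iodoalkyl) lactones. The new quaternary centre C5 is controlled by the C4 carbinol: in the reacting conformer the C4–O bond should lie in the alkene plane syn to C6, a preference that the C5 methyl group should reinforce through A(1,2) strain, so the tethered carboxylate reaches C5 from the face that leaves the C4 hydroxyl cis to C6 and trans to the methyl group, which is the target arrangement (the descriptor of C5 reads R in 14 only because iodine raises the rank of C6). C6 (1S) follows from anti addition across the E-alkene and is erased in step 8. The step needs kinetic control (NaHCO3, 0 °C, so that the cis lactone does not equilibrate to the trans isomer) and chemoselectivity for the carboxylate over the two hydroxyls, which could only close three- or four-membered rings; the aryl benzyl ether should not be iodinated by I2 under these conditions.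

Step 8
Reactants: 14 (4S,5R)-5-{(1S,2R)-11-[4-(benzyloxy)phenyl]-2-hydroxy-1-iodo-2-methylundecyl}-4-hydroxy-5-methyloxolan-2-one
Product: 15 (4S,5S)-5-{(2R)-11-[4-(benzyloxy)phenyl]-2-hydroxy-2-methylundecyl}-4-hydroxy-5-methyloxolan-2-one
Conditions: Bu3SnH (3 equiv, 0.3 M), Et3B (0.2 equiv), air, toluene, 0 °C to rt
Reagents that add atoms: none
Why: Radical-chain hydrodeiodination, which turns C6 into the CH2 group of the target without touching C4, C5 or C7; the high stannane concentration and low temperature should keep hydrogen transfer faster than a 1,2-acyloxy shift of the β-(acyloxy)alkyl radical.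

Step 9
Reactants: 15 (4S,5S)-5-{(2R)-11-[4-(benzyloxy)phenyl]-2-hydroxy-2-methylundecyl}-4-hydroxy-5-methyloxolan-2-one
Product: 16 (4S,5S)-4-hydroxy-5-[(2R)-2-hydroxy-11-(4-hydroxyphenyl)-2-methylundecyl]-5-methyloxolan-2-one
Conditions: H2 (1 atm), 10% Pd/C, EtOAc, rt
Reagents that add atoms: none
Why: Hydrogenolysis of the aryl benzyl ether under neutral conditions, which should leave the lactone, the β-hydroxyl and the tertiary carbinol untouched (base, which could dehydrate the β-hydroxy lactone, is avoided).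

**Compound list**

1 | 4-(benzyloxy)phenylmagnesium bromide | Br[Mg]c1ccc(OCc2ccccc2)cc1 | starting material
2 | 1,8-dibromooctane | BrCCCCCCCCBr | starting material
3 | 1-(benzyloxy)-4-(8-bromooctyl)benzene | BrCCCCCCCCc1ccc(OCc2ccccc2)cc1 | intermediate
4 | (S)-2-methylglycidol, (2S)-(2-methyloxiran-2-yl)methanol | C[C@@]1(CO1)CO | starting material
5 | {8-[4-(benzyloxy)phenyl]octyl}magnesium bromide (not isolated) | Br[Mg]CCCCCCCCc1ccc(OCc2ccccc2)cc1 | intermediate
6 | (2R)-11-[4-(benzyloxy)phenyl]-2-methylundecane-1,2-diol | C[C@@](O)(CCCCCCCCCc1ccc(OCc2ccccc2)cc1)CO | intermediate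
7 | (2R)-11-[4-(benzyloxy)phenyl]-2-hydroxy-2-methylundecanal | C[C@@](O)(CCCCCCCCCc1ccc(OCc2ccccc2)cc1)C=O | intermediate
8 | 2-(triphenylphosphoranylidene)propanal | CC(C=O)=P(c1ccccc1)(c1ccccc1)c1ccccc1 | starting material
9 | (2E,4R)-13-[4-(benzyloxy)phenyl]-4-hydroxy-2,4-dimethyltridec-2-enal | C[C@@](O)(CCCCCCCCCc1ccc(OCc2ccccc2)cc1)/C=C(\C)C=O | intermediate
10 | (S)-HYTRA, (1S)-2-hydroxy-1,2,2-triphenylethyl acetate | CC(=O)O[C@@H](c1ccccc1)C(O)(c1ccccc1)c1ccccc1 | starting material
11 | dilithium enolate–alkoxide of (S)-HYTRA, doubly deprotonated 10 (not isolated) | [Li+].[Li+].C=C([O-])O[C@@H](c1ccccc1)C([O-])(c1ccccc1)c1ccccc1 | intermediate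
12 | (1S)-2-hydroxy-1,2,2-triphenylethyl (3S,4E,6R)-15-[4-(benzyloxy)phenyl]-3,6-dihydroxy-4,6-dimethylpentadec-4-enoate | O=C(C[C@H](O)/C(C)=C/[C@](C)(O)CCCCCCCCCc1ccc(OCc2ccccc2)cc1)O[C@@H](c1ccccc1)C(O)(c1ccccc1)c1ccccc1 | intermediate
13 | (3S,4E,6R)-15-[4-(benzyloxy)phenyl]-3,6-dihydroxy-4,6-dimethylpentadec-4-enoic acid | OC(=O)C[C@H](O)/C(C)=C/[C@](C)(O)CCCCCCCCCc1ccc(OCc2ccccc2)cc1 | intermediate
14 | (4S,5R)-5-{(1S,2R)-11-[4-(benzyloxy)phenyl]-2-hydroxy-1-iodo-2-methylundecyl}-4-hydroxy-5-methyloxolan-2-one | C[C@@](O)(CCCCCCCCCc1ccc(OCc2ccccc2)cc1)[C@H](I)[C@]1(C)OC(=O)C[C@@H]1O | intermediate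
15 | (4S,5S)-5-{(2R)-11-[4-(benzyloxy)phenyl]-2-hydroxy-2-methylundecyl}-4-hydroxy-5-methyloxolan-2-one | C[C@@](O)(CCCCCCCCCc1ccc(OCc2ccccc2)cc1)C[C@]1(C)OC(=O)C[C@@H]1O | intermediate
16 | (4S,5S)-4-hydroxy-5-[(2R)-2-hydroxy-11-(4-hydroxyphenyl)-2-methylundecyl]-5-methyloxolan-2-one | C[C@@](O)(CCCCCCCCCc1ccc(O)cc1)C[C@]1(C)OC(=O)C[C@@H]1O | target

**Step count and risks**

Total step count: 9. Longest linear sequence: 9 steps (1 to 16).

Step 7. The risk is poor facial selectivity in the ring closure: the C4 hydroxyl may not hold the in-plane conformer well enough in this congested alkene, or the cis iodolactone may equilibrate, so that the C5 epimer forms. The fallback sets C5 by reagent control before the ring exists and closes the ring by acylation. It sets out from 9. Luche reduction (NaBH4, CeCl3·7H2O, MeOH, 0 °C) should give (2E,4R)-13-[4-(benzyloxy)phenyl]-2,4-dimethyltridec-2-ene-1,4-diol F1. Sharpless asymmetric epoxidation (Ti(Oi-Pr)4, D-(−)-diethyl tartrate, t-BuOOH, 4 Å sieves, CH2Cl2, −20 °C) should give [(2R,3R)-3-{(2R)-11-[4-(benzyloxy)phenyl]-2-hydroxyundecan-2-yl}-2-methyloxiran-2-yl]methanol F2. Hydride opening at C6, directed by the C7 alkoxide (NaAlH2(OCH2CH2OCH3)2, THF, 0 °C), should give (2S,4R)-13-[4-(benzyloxy)phenyl]-2,4-dimethyltridecane-1,2,4-triol F3. IBX in DMSO should give (2S,4R)-13-[4-(benzyloxy)phenyl]-2,4-dihydroxy-2,4-dimethyltridecanal F4. The aldol conditions of step 5 should give (1S)-2-hydroxy-1,2,2-triphenylethyl (3S,4S,6R)-15-[4-(benzyloxy)phenyl]-3,4,6-trihydroxy-4,6-dimethylpentadecanoate F5. Saponification (KOH, MeOH/H2O) and acidification should lactonise the C5 hydroxyl onto the carboxyl group and return to the route at 15.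

Step 5. The risk is insufficient facial selectivity of the dianion addition, or proton exchange with the lithium alkoxide of 9, so that the C4 epimer of 12 forms. The fallback makes the C3–C4 bond without stereocontrol and sets C4 afterwards by a catalyst-controlled ketone reduction. It sets out from 9. A Reformatsky reaction (Zn, BrCH2CO2Et, THF) should give ethyl (3RS,4E,6R)-15-[4-(benzyloxy)phenyl]-3,6-dihydroxy-4,6-dimethylpentadec-4-enoate F6. MnO2 in CH2Cl2 should oxidise the allylic carbinol to ethyl (4E,6R)-15-[4-(benzyloxy)phenyl]-6-hydroxy-4,6-dimethyl-3-oxopentadec-4-enoate F7. Noyori asymmetric hydrogenation of the β-keto ester (H2, RuCl2[(R)-BINAP], EtOH) should give ethyl (3S,4E,6R)-15-[4-(benzyloxy)phenyl]-3,6-dihydroxy-4,6-dimethylpentadec-4-enoate F8. LiOH in THF/H2O should then return to the route at 13.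

Step 4. The risk is that olefination of the hindered, unprotected α-hydroxy aldehyde by the weakly nucleophilic formyl ylide is slower than self-condensation or thermal α-ketol rearrangement of 7. The fallback is a Horner–Wadsworth–Emmons reaction at the amide oxidation level followed by reduction. It sets out from 7. Diethyl [1-(methoxy(methyl)amino)-1-oxopropan-2-yl]phosphonate with LiCl and DBU in MeCN at rt should give (2E,4R)-13-[4-(benzyloxy)phenyl]-4-hydroxy-N-methoxy-N,2,4-trimethyltridec-2-enamide F9. i-Bu2AlH in THF at −78 °C should reduce the N-methoxy-N-methyl amide and return to the route at 9.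

**Further compounds**

F1 | step 7 | (2E,4R)-13-[4-(benzyloxy)phenyl]-2,4-dimethyltridec-2-ene-1,4-diol | C[C@@](O)(CCCCCCCCCc1ccc(OCc2ccccc2)cc1)/C=C(\C)CO
F2 | step 7 | [(2R,3R)-3-{(2R)-11-[4-(benzyloxy)phenyl]-2-hydroxyundecan-2-yl}-2-methyloxiran-2-yl]methanol | C[C@@](O)(CCCCCCCCCc1ccc(OCc2ccccc2)cc1)[C@H]1O[C@]1(C)CO
F3 | step 7 | (2S,4R)-13-[4-(benzyloxy)phenyl]-2,4-dimethyltridecane-1,2,4-triol | C[C@@](O)(CCCCCCCCCc1ccc(OCc2ccccc2)cc1)C[C@](C)(O)CO
F4 | step 7 | (2S,4R)-13-[4-(benzyloxy)phenyl]-2,4-dihydroxy-2,4-dimethyltridecanal | C[C@@](O)(CCCCCCCCCc1ccc(OCc2ccccc2)cc1)C[C@](C)(O)C=O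
F5 | step 7 | (1S)-2-hydroxy-1,2,2-triphenylethyl (3S,4S,6R)-15-[4-(benzyloxy)phenyl]-3,4,6-trihydroxy-4,6-dimethylpentadecanoate | O=C(C[C@H](O)[C@@](C)(O)C[C@](C)(O)CCCCCCCCCc1ccc(OCc2ccccc2)cc1)O[C@@H](c1ccccc1)C(O)(c1ccccc1)c1ccccc1
F6 | step 5 | ethyl (3RS,4E,6R)-15-[4-(benzyloxy)phenyl]-3,6-dihydroxy-4,6-dimethylpentadec-4-enoate | CCOC(=O)CC(O)/C(C)=C/[C@](C)(O)CCCCCCCCCc1ccc(OCc2ccccc2)cc1
F7 | step 5 | ethyl (4E,6R)-15-[4-(benzyloxy)phenyl]-6-hydroxy-4,6-dimethyl-3-oxopentadec-4-enoate | CCOC(=O)CC(=O)/C(C)=C/[C@](C)(O)CCCCCCCCCc1ccc(OCc2ccccc2)cc1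
F8 | step 5 | ethyl (3S,4E,6R)-15-[4-(benzyloxy)phenyl]-3,6-dihydroxy-4,6-dimethylpentadec-4-enoate | CCOC(=O)C[C@H](O)/C(C)=C/[C@](C)(O)CCCCCCCCCc1ccc(OCc2ccccc2)cc1
F9 | step 4 | (2E,4R)-13-[4-(benzyloxy)phenyl]-4-hydroxy-N-methoxy-N,2,4-trimethyltridec-2-enamide | C[C@@](O)(CCCCCCCCCc1ccc(OCc2ccccc2)cc1)/C=C(\C)C(=O)N(C)OC
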